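# Total synthesis of 7α-acetoxy-6,7-dihydroicetexone, (4S,5S,7R,10S)

Convention used throughout (icetexane numbering): ring A = C1–C5 and C10; ring B = C5, C6, C7, C8, C9, C20, C10 (seven-membered); ring C = C8, C9, C11–C14. C18 is the methyl on C4, C19 the lactone carbonyl on C4, and the lactone oxygen sits on C10.

## Retrosynthetic overview

1. Target 18 ⇐ 17 ⇐ 16: the hydroxyquinone is unveiled last from an 11,12,14-trimethoxyarene; the C7–OAc bond comes from benzylic C–H acetoxylation of 15.
2. Key disconnection, the C10–O lactone bond: anti protolactonisation of the dearomatised acid 13 builds the bridged γ-lactone and sets C5 and C10 from C4 (then C2=C3 hydrogenation).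
3. C4 and its methyl: reductive dearomatisation with enantioselective methylation of the ring-A benzoic acid 11.
4. Ring B: Friedel–Crafts acylation/deoxygenation of the symmetric diacid 9 (C20–C9 bond); the C6–C7 bond comes from benzylation of lithiated dimethyl 2-methylisophthalate with chloride 5.
5. Ring order: rings C and A enter as arenes → ring B → ring A dearomatised → lactone ring → quinone.

## Route

Step 1
Reactants: 1 1,2,4-trimethoxybenzene
Product: 3 2-(2,3,6-trimethoxyphenyl)propan-2-ol, via (2,3,6-trimethoxyphenyl)lithium 2 (not isolated)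
Conditions: n-BuLi (1.1 equiv), THF, 0 °C to rt, 2 h; acetone, −78 °C to rt; H2O
Reagents that add atoms: acetone CC(C)=O
Why: Directed ortho-metalation takes place at the only position flanked by two methoxy groups, and the aryllithium adds 1,2 to acetone.

Step 2
Reactants: 3 2-(2,3,6-trimethoxyphenyl)propan-2-ol
Product: 4 2-isopropyl-1,3,4-trimethoxybenzene
Conditions: Et3SiH (2.5 equiv), TFA, CH2Cl2, 0 °C to rt
Reagents that add atoms: none
Why: Ionic hydrogenation; the tertiary benzylic cation, stabilised by two ortho methoxy groups, is trapped by hydride from the silane.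

Step 3
Reactants: 4 2-isopropyl-1,3,4-trimethoxybenzene
Product: 5 1-(chloromethyl)-3-isopropyl-2,4,5-trimethoxybenzene
Conditions: (CH2O)n, HCl (g), 1,4-dioxane, 10 °C; used crude
Reagents that add atoms: formaldehyde (as paraformaldehyde) C=O; hydrogen chloride Cl
Why: Blanc chloromethylation goes to the one free position that is ortho to one methoxy group and para to another (the future C8), not to the position para to isopropyl.

Step 4
Reactants: 5 1-(chloromethyl)-3-isopropyl-2,4,5-trimethoxybenzene; 6 dimethyl 2-methylisophthalate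
Product: 8 dimethyl 2-[2-(3-isopropyl-2,4,5-trimethoxyphenyl)ethyl]benzene-1,3-dicarboxylate, via lithiated diester 7 (not isolated)
Conditions: 6 (1.3 equiv), LiN(i-Pr)2 (1.3 equiv), THF, −78 °C, 30 min; then 5, −78 to −40 °C
Reagents that add atoms: none
Why: Lateral lithiation of the methyl group flanked by two esters gives a stabilised benzylic anion that displaces the activated benzylic chloride (SN2), forming the C6–C7 bond.

Step 5
Reactants: 8 dimethyl 2-[2-(3-isopropyl-2,4,5-trimethoxyphenyl)ethyl]benzene-1,3-dicarboxylate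
Product: 9 2-[2-(3-isopropyl-2,4,5-trimethoxyphenyl)ethyl]benzene-1,3-dicarboxylic acid
Conditions: KOH (6 equiv), MeOH–H2O (3:1), reflux; then 2 M HCl
Reagents that add atoms: potassium hydroxide [K+].[OH-]
Why: Plain saponification of two aryl methyl esters gives the symmetric diacid.

Step 6
Reactants: 9 2-[2-(3-isopropyl-2,4,5-trimethoxyphenyl)ethyl]benzene-1,3-dicarboxylic acid
Product: 11 8-isopropyl-6,7,9-trimethoxy-10,11-dihydro-5H-dibenzo[a,d][7]annulene-1-carboxylic acid, via keto acid 10 (not isolated)
Conditions: (CF3CO)2O (3 equiv), TFA, CH2Cl2, 0 °C to rt; then Et3SiH (4 equiv), TfOH (5 mol %), rt; aqueous work-up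
Reagents that add atoms: none
Why: Because 9 is symmetric, either carboxyl (as its mixed trifluoroacetic anhydride) acylates the only free position of ring C (C9, ortho to OMe) in a seven-membered-ring Friedel–Crafts acylation, and the electron-rich diaryl ketone is then reduced to CH2 (C20) by ionic hydrogenation in the same acidic medium.

Step 7
Reactants: 11 8-isopropyl-6,7,9-trimethoxy-10,11-dihydro-5H-dibenzo[a,d][7]annulene-1-carboxylic acid
Product: 13 (1S)-8-isopropyl-6,7,9-trimethoxy-1-methyl-4,5,10,11-tetrahydro-1H-dibenzo[a,d][7]annulene-1-carboxylic acid, via dilithium dienediolate 12 (not isolated)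
Conditions: C2-symmetric N1,N3-bis[1-phenyl-2-(piperidin-1-yl)ethyl]propane-1,3-diamine (1.05 equiv, the antipode that gives the S acid), n-BuLi (1.0 equiv), THF, −78 °C; lithium 4,4'-di-tert-butylbiphenylide (2.0 equiv), −78 °C; n-BuLi (1.0 equiv); MeI (3 equiv), −78 °C; aq. HCl (tetramine recovered by acid extraction)
Reagents that add atoms: iodomethane CI
Why: Proposed new method: two-electron reduction of the lithium benzoate by the arene radical anion gives a trianion that is protonated at the para carbon (C1) by one N–H of the chiral tetramine, so the 1,4-dihydrobenzoate enediolate 12 is formed already bound to the resulting chiral lithium amide; after the second N–H is lithiated, the C2-symmetric dilithium diamide/enediolate mixed aggregate shields one face of the planar dienediolate and MeI attacks the α-carbon C4 (the usual site for Birch dienolates) from the open face to give the 4S quaternary centre (the facial sense is not predictable for this substrate class, and both antipodes of the tetramine are equally accessible); the closest known reactions are ammonia-free Birch reductive alkylation with arene radical anions and an amine proton source, and enantioselective alkylation of carboxylic acid enediolates with chiral lithium amides as traceless auxiliaries, which is known for arylacetic acids but not for dearomatised dienediolates or in one flask with the reduction.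

Step 8
Reactants: 13 (1S)-8-isopropyl-6,7,9-trimethoxy-1-methyl-4,5,10,11-tetrahydro-1H-dibenzo[a,d][7]annulene-1-carboxylic acid
Product: 14 (4S,5S,10S)-11,12,14-trimethoxyicetexa-2,8,11,13-tetraen-19,10-olide
Conditions: TfOH (10 mol %), CH2Cl2, 0 °C to rt
Reagents that add atoms: none
Why: Brønsted-acid protolactonisation: protonation of the tetrasubstituted C5=C10 alkene at C5 gives the tertiary C10 cation, which the C19 carboxyl can reach only from the β-face while the proton enters C5 anti on the α-face, so C10 (S) and C5 (S, H-5α, also the more stable epimer with C6 equatorial on ring A) are set from C4; the disubstituted C2=C3 alkene would need a secondary cation and is untouched.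

Step 9
Reactants: 14 (4S,5S,10S)-11,12,14-trimethoxyicetexa-2,8,11,13-tetraen-19,10-olide
Product: 15 (4S,5S,10S)-11,12,14-trimethoxyicetexa-8,11,13-trien-19,10-olide
Conditions: H2 (1 atm), 10% Pd/C, EtOAc, rt
Reagents that add atoms: none
Why: Heterogeneous hydrogenation saturates the only alkene without creating a stereocentre, and the lactone C10–O bond is not benzylic so it is not hydrogenolysed.

Step 10
Reactants: 15 (4S,5S,10S)-11,12,14-trimethoxyicetexa-8,11,13-trien-19,10-olide
Product: 16 (4S,5S,7R,10S)-7-acetoxy-11,12,14-trimethoxyicetexa-8,11,13-trien-19,10-olide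
Conditions: DDQ (1.3 equiv), AcOH–CH2Cl2 (1:3), rt to 40 °C
Reagents that add atoms: acetic acid CC(=O)O
Why: DDQ-mediated benzylic C–H acetoxylation: hydride is abstracted only from C7, whose cation is stabilised by the para (C12) and ortho (C14) methoxy groups (C20 is neopentylic, next to the C10–O bond and has no para donor), and acetic acid is expected to capture the planar cation from the α-face, anti to the β-lactone bridge over ring B, to give the 7R (7α) acetate.

Step 11
Reactants: 16 (4S,5S,7R,10S)-7-acetoxy-11,12,14-trimethoxyicetexa-8,11,13-trien-19,10-olide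
Product: 17 (4S,5S,7R,10S)-7-acetoxy-12-methoxy-11,14-dioxoicetexa-8,12-dien-19,10-olide
Conditions: (NH4)2Ce(NO3)6 (2.5 equiv), MeCN–H2O (3:1), 0 °C, 15 min
Reagents that add atoms: water O
Why: Oxidative demethylation of the para-related C11/C14 methoxy pair by tetravalent cerium gives the 2-methoxy-1,4-benzoquinone, after which the C7 acetate is no longer ionisable.

Step 12
Reactants: 17 (4S,5S,7R,10S)-7-acetoxy-12-methoxy-11,14-dioxoicetexa-8,12-dien-19,10-olide
Product: 18 7α-acetoxy-6,7-dihydroicetexone, (4S,5S,7R,10S)-7-acetoxy-12-hydroxy-11,14-dioxoicetexa-8,12-dien-19,10-olide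
Conditions: BCl3 (2.5 equiv), CH2Cl2, −78 to −40 °C; then H2O
Reagents that add atoms: none
Why: Lewis-acid ether cleavage: BCl3 chelates the C11 carbonyl and the adjacent C12 methoxy oxygen and cleaves only this vinylogous methyl ester at low temperature, leaving the acetate, the lactone and all four stereocentres untouched.

## Compound list

1 | 1,2,4-trimethoxybenzene | COc1ccc(OC)c(OC)c1 | starting material
2 | (2,3,6-trimethoxyphenyl)lithium | COc1ccc(OC)c(OC)c1[Li] | intermediate
3 | 2-(2,3,6-trimethoxyphenyl)propan-2-ol | COc1ccc(OC)c(OC)c1C(C)(C)O | intermediate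
4 | 2-isopropyl-1,3,4-trimethoxybenzene | COc1ccc(OC)c(OC)c1C(C)C | intermediate
5 | 1-(chloromethyl)-3-isopropyl-2,4,5-trimethoxybenzene | ClCc1cc(OC)c(OC)c(C(C)C)c1OC | intermediate
6 | dimethyl 2-methylisophthalate | COC(=O)c1cccc(C(=O)OC)c1C | starting material
7 | [2,6-bis(methoxycarbonyl)phenyl]methyllithium | COC(=O)c1cccc(C(=O)OC)c1C[Li] | intermediate
8 | dimethyl 2-[2-(3-isopropyl-2,4,5-trimethoxyphenyl)ethyl]benzene-1,3-dicarboxylate | COC(=O)c1cccc(C(=O)OC)c1CCc1cc(OC)c(OC)c(C(C)C)c1OC | intermediate
9 | 2-[2-(3-isopropyl-2,4,5-trimethoxyphenyl)ethyl]benzene-1,3-dicarboxylic acid | OC(=O)c1cccc(C(=O)O)c1CCc1cc(OC)c(OC)c(C(C)C)c1OC | intermediate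
10 | 8-isopropyl-6,7,9-trimethoxy-5-oxo-10,11-dihydro-5H-dibenzo[a,d][7]annulene-1-carboxylic acid | OC(=O)c1cccc2c1CCc1c(OC)c(C(C)C)c(OC)c(OC)c1C2=O | intermediate
11 | 8-isopropyl-6,7,9-trimethoxy-10,11-dihydro-5H-dibenzo[a,d][7]annulene-1-carboxylic acid | OC(=O)c1cccc2c1CCc1c(OC)c(C(C)C)c(OC)c(OC)c1C2 | intermediate
12 | dilithium enediolate of 8-isopropyl-6,7,9-trimethoxy-4,5,10,11-tetrahydro-1H-dibenzo[a,d][7]annulene-1-carboxylic acid (exocyclic C1=C(OLi)2) | [Li]OC(O[Li])=C1C=CCC2=C1CCc1c(OC)c(C(C)C)c(OC)c(OC)c1C2 | intermediate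
13 | (1S)-8-isopropyl-6,7,9-trimethoxy-1-methyl-4,5,10,11-tetrahydro-1H-dibenzo[a,d][7]annulene-1-carboxylic acid (C4 = S) | C[C@]1(C(=O)O)C=CCC2=C1CCc1c(OC)c(C(C)C)c(OC)c(OC)c1C2 | intermediate
14 | (4S,5S,10S)-11,12,14-trimethoxyicetexa-2,8,11,13-tetraen-19,10-olide | C1C[C@@H]2[C@]3(CC=C[C@]2(C)C(=O)O3)Cc2c1c(OC)c(C(C)C)c(OC)c2OC | intermediate
15 | (4S,5S,10S)-11,12,14-trimethoxyicetexa-8,11,13-trien-19,10-olide | C1C[C@@H]2[C@]3(CCC[C@]2(C)C(=O)O3)Cc2c1c(OC)c(C(C)C)c(OC)c2OC | intermediate
16 | (4S,5S,7R,10S)-7-acetoxy-11,12,14-trimethoxyicetexa-8,11,13-trien-19,10-olide | CC(=O)O[C@@H]1C[C@@H]2[C@]3(CCC[C@]2(C)C(=O)O3)Cc2c1c(OC)c(C(C)C)c(OC)c2OC | intermediate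
17 | (4S,5S,7R,10S)-7-acetoxy-12-methoxy-11,14-dioxoicetexa-8,12-dien-19,10-olide | CC(=O)O[C@@H]1C[C@@H]2[C@]3(CCC[C@]2(C)C(=O)O3)CC2=C1C(=O)C(C(C)C)=C(OC)C2=O | intermediate
18 | 7α-acetoxy-6,7-dihydroicetexone, (4S,5S,7R,10S) | CC(=O)O[C@@H]1C[C@@H]2[C@]3(CCC[C@]2(C)C(=O)O3)CC2=C1C(=O)C(C(C)C)=C(O)C2=O | target

## Step count and risk

Total steps: 12. Longest linear sequence: 12 (from 1,2,4-trimethoxybenzene; diester 6 enters at step 4).

The three steps most likely to fail:

**Step 7 (proposed new method; low ee or incomplete reduction).** The fallback is known chemistry; it sets out from 11 and comes back at 14. Acid 11 is converted (oxalyl chloride, cat. DMF; then (S)-2-(methoxymethyl)pyrrolidine, Et3N) into the chiral prolinol-ether benzamide F1. Auxiliary-controlled Birch reduction–methylation (K, NH3–THF, t-BuOH 1 equiv, −78 °C; MeI) gives the (4S)-1,4-diene amide F2. Aqueous acid (6 M H2SO4–dioxane) then effects amide-assisted protolactonisation through the cyclic iminium ether, whose hydrolysis releases the auxiliary and gives 14. The (S)-auxiliary is drawn by analogy with 2-alkylbenzamides; I could not confirm its facial sense for this fused substrate, and the antipode is equally available.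

**Step 10 (7β-acetate, epimer mixture or elimination to the C6=C7 styrene).** The fallback sets out from 15 and comes back at 16. DDQ in wet dioxane oxidises C7 to the aryl ketone F3. Catalyst-controlled reduction with (S)-2-methyl-CBS-oxazaborolidine (20 mol %) and BH3·SMe2 (aryl as the large group) gives the 7R (7α) alcohol F4. Ac2O, pyridine and DMAP then give 16.

**Step 4 (labile benzylic chloride 5, self-condensation or double alkylation of anion 7).** The fallback sets out from 4 (with 6) and comes back at 9. Rieche formylation of 4 (Cl2CHOMe, TiCl4, CH2Cl2, −78 to 0 °C) gives 3-isopropyl-2,4,5-trimethoxybenzaldehyde F5. Lithiated diester 7 adds to F5 and the aldolate lactonises to the racemic 3-aryl-3,4-dihydroisocoumarin ester F6, whose stereocentre is erased next. Hydrogenolysis of its benzylic C–O bond (H2, Pd/C, AcOH) gives the acid ester F7, and KOH hydrolysis gives 9.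

## Further compounds

F1 | step 7 | [(2S)-2-(methoxymethyl)pyrrolidin-1-yl](8-isopropyl-6,7,9-trimethoxy-10,11-dihydro-5H-dibenzo[a,d][7]annulen-1-yl)methanone | COC[C@@H]1CCCN1C(=O)c1cccc2c1CCc1c(OC)c(C(C)C)c(OC)c(OC)c1C2
F2 | step 7 | [(2S)-2-(methoxymethyl)pyrrolidin-1-yl][(1S)-8-isopropyl-6,7,9-trimethoxy-1-methyl-4,5,10,11-tetrahydro-1H-dibenzo[a,d][7]annulen-1-yl]methanone | COC[C@@H]1CCCN1C(=O)[C@@]1(C)C=CCC2=C1CCc1c(OC)c(C(C)C)c(OC)c(OC)c1C2
F3 | step 10 | (4S,5S,10S)-11,12,14-trimethoxy-7-oxoicetexa-8,11,13-trien-19,10-olide | O=C1C[C@@H]2[C@]3(CCC[C@]2(C)C(=O)O3)Cc2c1c(OC)c(C(C)C)c(OC)c2OC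
F4 | step 10 | (4S,5S,7R,10S)-7-hydroxy-11,12,14-trimethoxyicetexa-8,11,13-trien-19,10-olide | O[C@@H]1C[C@@H]2[C@]3(CCC[C@]2(C)C(=O)O3)Cc2c1c(OC)c(C(C)C)c(OC)c2OC
F5 | step 4 | 3-isopropyl-2,4,5-trimethoxybenzaldehyde | COc1c(C=O)cc(OC)c(OC)c1C(C)C
F6 | step 4 | methyl 3-(3-isopropyl-2,4,5-trimethoxyphenyl)-1-oxoisochromane-5-carboxylate (racemic) | COC(=O)c1cccc2c1CC(OC2=O)c1cc(OC)c(OC)c(C(C)C)c1OC
F7 | step 4 | 3-(methoxycarbonyl)-2-[2-(3-isopropyl-2,4,5-trimethoxyphenyl)ethyl]benzoic acid | COC(=O)c1cccc(C(=O)O)c1CCc1cc(OC)c(OC)c(C(C)C)c1OC
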